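**Plan**

- Retrosynthesis: the benzyl and silyl ethers come off last. The N2–C1 bond of the lactam is traced back to an O–C1 imidate bond (1,3 shift from O to N). The iminolactone is then cut at C3a–C3, C7a–C1 and O–C3 into 3-methoxybenzyne, an isocyanide and a naphtho[1,8-bc]furan-2-one. The lactone is cut at its acyl carbon (CO) and the naphthalene by a Stobbe benzannulation.
- Forward: the naphthalene ring is built first, then the peri-lactone ring, then the five-membered iminolactone ring in the three-component coupling; this ring is isomerized to the lactam ring before deprotection.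
- Enabling feature: ring A bears on three neighbouring atoms the methoxy group (C7), the spiro carbon C1 (on C7a) and the carbonyl carbon C3 (on C3a). This is the pattern 3-methoxybenzyne gives when a carbon nucleophile enters at C3a and the C7a anion takes an electrophile.
- Stereochemistry: the spiro carbon C1 is the only stereocenter. It forms racemic in the coupling and is set as R by a chiral phosphoric acid in an enantioconvergent imidate-to-lactam shift. The two deprotections are buffered or neutral and should not ionize C1.

Key step: step 9

Assumption: the face preferred by the chiral phosphate cannot be predicted, so TRIP, 3,3'-bis(2,4,6-triisopropylphenyl)-1,1'-binaphthyl-2,2'-diyl hydrogen phosphate, is used as the enantiomer that proves to give the R product. Locants C1, N2, C3, C3a to C7a are those of the isoindolinone ring; primed locants are those of the naphtho[1,8-bc]furan.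

**Route**

Step 1
Reactants: 1 4-(benzyloxy)benzaldehyde; 2 dimethyl succinate
Product: 3 (E)-4-[4-(benzyloxy)phenyl]-3-(methoxycarbonyl)but-3-enoic acid
Conditions: KOtBu, tBuOH, reflux; aq. HCl
Reagents that add atoms: none
Why: Stobbe condensation: aldol addition, lactonization and eliminative ring opening give the alkylidenesuccinic half-ester with the aryl group cis to the CH2CO2H arm (E), the geometry the benzannulation needs.

Step 2
Reactants: 3
Product: 5 methyl 4-acetoxy-6-(benzyloxy)-2-naphthoate, via methyl 6-(benzyloxy)-4-hydroxy-2-naphthoate 4 (not isolated)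
Conditions: Ac2O, NaOAc, reflux
Reagents that add atoms: acetic anhydride, CC(=O)OC(C)=O
Why: Stobbe benzannulation, second stage: the mixed anhydride closes by intramolecular Friedel–Crafts acylation at a ring position ortho to the alkene (both are equivalent), the ketone enolizes to naphthol 4 and acetic anhydride acetylates it in the same flask.

Step 3
Reactants: 5
Product: 6 methyl 4-acetoxy-6-(benzyloxy)-5-bromo-2-naphthoate
Conditions: NBS, MeCN, 0 °C to rt, dark
Reagents that add atoms: N-bromosuccinimide, O=C1CCC(=O)N1Br
Why: Electrophilic aromatic bromination: a 2-alkoxynaphthalene reacts at the adjacent alpha position, here C5, while the ester and the acetate deactivate the other ring, so bromine should enter only at the peri position that later carries the lactone carbon.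

Step 4
Reactants: 6
Product: 7 7-(benzyloxy)-8-bromo-3-(hydroxymethyl)naphthalen-1-ol
Conditions: LiAlH4, THF, 0 °C; aq. NaOH work-up
Reagents that add atoms: none
Why: Hydride reduction: LiAlH4 takes the methyl ester to the primary alcohol and cleaves the aryl acetate in the same operation, and at 0 °C it leaves the aryl bromide and the benzyl ether alone.

Step 5
Reactants: 7
Product: 8 7-(benzyloxy)-8-bromo-3-methylnaphthalen-1-ol
Conditions: Et3SiH, CF3CO2H, CH2Cl2, 0 °C to rt
Reagents that add atoms: none
Why: Ionic hydrogenation: the naphthylmethyl cation formed in acid is stabilized through the ring by the C7 benzyloxy group (2,6-type conjugation) and is reduced by the silane, conditions under which an aryl bromide, a benzyl aryl ether and a naphthol persist.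

Step 6
Reactants: 8
Product: 9 3-(benzyloxy)-7-methyl-2H-naphtho[1,8-bc]furan-2-one
Conditions: Pd(OAc)2, Xantphos, CO (1 atm), Et3N, toluene, 100 °C
Reagents that add atoms: carbon monoxide, [C-]#[O+]
Why: Palladium-catalysed carbonylative lactonization: zerovalent palladium inserts into the C–Br bond, CO insertion gives the acylpalladium species and the peri hydroxyl captures it in a five-membered ring closure, the usual way from a halo arene with a nearby OH to a lactone.

Step 7
Reactants: 10 N-(2-hydroxyethyl)formamide
Product: 11 N-[2-(triisopropylsilyloxy)ethyl]formamide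
Conditions: iPr3SiCl, imidazole, DMF, rt
Reagents that add atoms: chlorotriisopropylsilane, CC(C)[Si](Cl)(C(C)C)C(C)C
Why: Imidazole-promoted O-silylation of the primary alcohol; the formamide N–H does not react, and the triisopropylsilyl ether is chosen because it tolerates the fluoride of step 9 better than smaller silyl groups.

Step 8
Reactants: 11
Product: 12 2-(triisopropylsilyloxy)ethyl isocyanide
Conditions: POCl3, Et3N, CH2Cl2, 0 °C
Reagents that add atoms: none
Why: Dehydration of an N-monosubstituted formamide with POCl3 and a tertiary amine is the standard isocyanide synthesis and does not touch a silyl ether.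

Step 9
Reactants: 13 3-methoxy-2-(trimethylsilyl)phenyl trifluoromethanesulfonate; 12 2-(triisopropylsilyloxy)ethyl isocyanide; 9 3-(benzyloxy)-7-methyl-2H-naphtho[1,8-bc]furan-2-one
Product: 15 rac-3'-(benzyloxy)-7-methoxy-7'-methyl-N-[2-(triisopropylsilyloxy)ethyl]-3H-spiro[2-benzofuran-1,2'-naphtho[1,8-bc]furan]-3-imine, via 3-methoxybenzyne 14 (not isolated)
Conditions: CsF, MeCN/THF (1:1), rt; 12 and 13 in excess, 13 added slowly; filtration through basic Al2O3
Reagents that add atoms: none
Why: Fluoride removes the trimethylsilyl group of 13 and triflate leaves to give aryne 14; the isocyanide carbon of 12 adds to the aryne carbon remote from the methoxy group (future C3a), the aryl anion thus placed on C7a adds to the strained lactone carbonyl of 9, and the tetrahedral alkoxide closes on the neighbouring nitrilium carbon. The closest known reaction is the three-component coupling of arynes, isocyanides and aryl esters to 3-aryloxy-1-iminoisobenzofurans, of which a peri-fused aryl lactone is a cyclic case. The single ring formed, the iminolactone, closes in the 5-exo-dig mode, and because the lactone oxygen stays tethered, an alkoxide that expels the naphthoxide can close again to the same oxide and is not lost. The spiro carbon arises without any controlling element, so 15 is racemic and its configuration is set in step 10. The step needs regioselective addition to the unsymmetrical aryne, which the inductive pull of the C7 methoxy group secures by favouring negative charge at C7a, and it needs the isocyanide to win the aryne ahead of fluoride or phenoxide, which excess 12 and slow release of 14 secure.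

Step 10
Reactants: 15
Product: 16 (R)-3'-(benzyloxy)-7-methoxy-7'-methyl-2-[2-(triisopropylsilyloxy)ethyl]spiro[isoindoline-1,2'-naphtho[1,8-bc]furan]-3-one
Conditions: TRIP (10 mol %, enantiomer chosen for the R configuration at C1), 4 Å MS, toluene, rt
Reagents that add atoms: none
Why: Proposed new method: the phosphoric acid protonates the imidate nitrogen and the O–C1 bond ionizes to a planar furanylium ion stabilized by two aryl groups and the ring oxygen, which stays paired with the chiral phosphate and hydrogen-bonded to the freed secondary amide, rotation about C7a–C1 lets both enantiomers of 15 reach the same ion pair, and the amide nitrogen then closes 5-exo-trig on the face chosen by the catalyst to give the much more stable lactam irreversibly, so C1 is set as R under catalyst control; the closest known reactions are the acid-promoted 1,3 shift from O to N of imidates whose O-alkyl group forms a stabilized cation (as in the trichloroacetimidate to trichloroacetamide rearrangement) and the chiral phosphoric acid catalysed additions to oxocarbenium and N-acyl ketiminium ion pairs.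

Step 11
Reactants: 16
Product: 17 (R)-3'-(benzyloxy)-2-(2-hydroxyethyl)-7-methoxy-7'-methylspiro[isoindoline-1,2'-naphtho[1,8-bc]furan]-3-one
Conditions: Bu4NF, AcOH, THF, 0 °C to rt
Reagents that add atoms: none
Why: Fluoride-mediated desilylation: the Si–O bond is cleaved while acetic acid keeps the medium near neutral, so the N,O-ketal, the lactam and the benzyl ether are untouched and C1 keeps its configuration.

Step 12
Reactants: 17
Product: 18 (R)-3'-hydroxy-2-(2-hydroxyethyl)-7-methoxy-7'-methylspiro[isoindoline-1,2'-naphtho[1,8-bc]furan]-3-one (CNP0434366.1)
Conditions: H2 (1 atm), Pd/C, EtOAc, rt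
Reagents that add atoms: none
Why: Catalytic hydrogenolysis cleaves the aryl benzyl ether quickly under neutral conditions, whereas the fully substituted spiro carbon is shielded from the catalyst surface, and no acid or base is present that could open the N,O-ketal or form a quinone methide from the free naphthol.

**Compound list**

1 | 4-(benzyloxy)benzaldehyde | O=Cc1ccc(OCc2ccccc2)cc1 | starting material
2 | dimethyl succinate | COC(=O)CCC(=O)OC | starting material
3 | (E)-4-[4-(benzyloxy)phenyl]-3-(methoxycarbonyl)but-3-enoic acid | COC(=O)/C(=C/c1ccc(OCc2ccccc2)cc1)CC(=O)O | intermediate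
4 | methyl 6-(benzyloxy)-4-hydroxy-2-naphthoate | COC(=O)c1cc(O)c2cc(OCc3ccccc3)ccc2c1 | intermediate (not isolated)
5 | methyl 4-acetoxy-6-(benzyloxy)-2-naphthoate | COC(=O)c1cc(OC(C)=O)c2cc(OCc3ccccc3)ccc2c1 | intermediate
6 | methyl 4-acetoxy-6-(benzyloxy)-5-bromo-2-naphthoate | COC(=O)c1cc(OC(C)=O)c2c(Br)c(OCc3ccccc3)ccc2c1 | intermediate
7 | 7-(benzyloxy)-8-bromo-3-(hydroxymethyl)naphthalen-1-ol | OCc1cc(O)c2c(Br)c(OCc3ccccc3)ccc2c1 | intermediate
8 | 7-(benzyloxy)-8-bromo-3-methylnaphthalen-1-ol | Cc1cc(O)c2c(Br)c(OCc3ccccc3)ccc2c1 | intermediate
9 | 3-(benzyloxy)-7-methyl-2H-naphtho[1,8-bc]furan-2-one | O=C1Oc2cc(C)cc3ccc(OCc4ccccc4)c1c23 | intermediate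
10 | N-(2-hydroxyethyl)formamide | O=CNCCO | starting material
11 | N-[2-(triisopropylsilyloxy)ethyl]formamide | O=CNCCO[Si](C(C)C)(C(C)C)C(C)C | intermediate
12 | 2-(triisopropylsilyloxy)ethyl isocyanide | [C-]#[N+]CCO[Si](C(C)C)(C(C)C)C(C)C | intermediate
13 | 3-methoxy-2-(trimethylsilyl)phenyl trifluoromethanesulfonate | COc1cccc(OS(=O)(=O)C(F)(F)F)c1[Si](C)(C)C | starting material
14 | 3-methoxybenzyne | COC1=CC=CC#C1 | intermediate (not isolated)
15 | rac-3'-(benzyloxy)-7-methoxy-7'-methyl-N-[2-(triisopropylsilyloxy)ethyl]-3H-spiro[2-benzofuran-1,2'-naphtho[1,8-bc]furan]-3-imine | COc1cccc2c1C1(Oc3cc(C)cc4ccc(OCc5ccccc5)c1c34)OC2=NCCO[Si](C(C)C)(C(C)C)C(C)C | intermediate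
16 | (R)-3'-(benzyloxy)-7-methoxy-7'-methyl-2-[2-(triisopropylsilyloxy)ethyl]spiro[isoindoline-1,2'-naphtho[1,8-bc]furan]-3-one | COc1cccc2c1[C@@]1(Oc3cc(C)cc4ccc(OCc5ccccc5)c1c34)N(CCO[Si](C(C)C)(C(C)C)C(C)C)C2=O | intermediate
17 | (R)-3'-(benzyloxy)-2-(2-hydroxyethyl)-7-methoxy-7'-methylspiro[isoindoline-1,2'-naphtho[1,8-bc]furan]-3-one | COc1cccc2c1[C@@]1(Oc3cc(C)cc4ccc(OCc5ccccc5)c1c34)N(CCO)C2=O | intermediate
18 | (R)-3'-hydroxy-2-(2-hydroxyethyl)-7-methoxy-7'-methylspiro[isoindoline-1,2'-naphtho[1,8-bc]furan]-3-one | COc1cccc2c1[C@@]1(Oc3cc(C)cc4ccc(O)c1c34)N(CCO)C2=O | target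

**Step count**

Total: 12 steps. Longest linear sequence: 10 steps (steps 1 to 6, then 9 to 12); steps 7 and 8 form the isocyanide branch.

**Steps most likely to fail**

1. Step 10. The shift may run with retention inside a tight ion pair, the nitrogen closing before the two rotamers of the cation exchange. The phosphate may also distinguish the two faces poorly, or the lactam may ionize again under the acid. Each of these would leave material of low enantiomeric purity. The fallback uses known reactions and sets out from 15. A catalytic amount of achiral diphenyl phosphate in toluene should bring about the same imidate-to-amide shift and give the racemic lactam F1. Bu4NF buffered with AcOH should remove the silyl group to give the racemic alcohol F2. Acylation with (1S)-camphanic chloride, Et3N and DMAP should give the pair of diastereomeric camphanates F3. Chromatography or crystallization should separate the camphanate with the R spiro carbon F4. K2CO3 in MeOH should cleave the ester, and the route is rejoined at 17.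

2. Step 9. The hindered C7a anion may be protonated by the solvent or add a second isocyanide before it reaches the lactone carbonyl. Fluoride or naphthoxide may also open the lactone and consume the aryne. The fallback replaces the aryne coupling by a directed ortho metalation and sets out from 9. 2-Aminoethanol is acylated with 3-methoxybenzoyl chloride to give N-(2-hydroxyethyl)-3-methoxybenzamide F5. Silylation with iPr3SiCl and imidazole gives N-[2-(triisopropylsilyloxy)ethyl]-3-methoxybenzamide F6. sBuLi and TMEDA in THF at −78 °C should lithiate the position between the amide and the methoxy group. Addition of this dianion to 9, followed by closure of the amide nitrogen on the released ketone, should give the racemic hydroxylactam F7. A chiral phosphoric acid with molecular sieves should then close the peri naphthol onto the N-acyl ketiminium ion, a catalysis type known for thiol, hydride and arene nucleophiles, and the route is rejoined at 16.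

3. Step 6. Oxidative addition into a C–Br bond flanked by the benzyloxy group and the peri hydroxyl may be slow. Loss of bromine by reduction or intermolecular ester formation may then outrun CO insertion and ring closure. The fallback replaces catalysis by an organolithium and sets out from 8. nBuLi (2.2 equiv) in THF at −78 °C should deprotonate the naphthol and exchange bromine for lithium. Quenching with CO2 and acidification should give 2-(benzyloxy)-8-hydroxy-6-methyl-1-naphthoic acid F8. This acid should close to the lactone with (CF3CO)2O or a carbodiimide, and the route is rejoined at 9.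

Further compounds
F1 | step 10 | rac-3'-(benzyloxy)-7-methoxy-7'-methyl-2-[2-(triisopropylsilyloxy)ethyl]spiro[isoindoline-1,2'-naphtho[1,8-bc]furan]-3-one | COc1cccc2c1C1(Oc3cc(C)cc4ccc(OCc5ccccc5)c1c34)N(CCO[Si](C(C)C)(C(C)C)C(C)C)C2=O
F2 | step 10 | rac-3'-(benzyloxy)-2-(2-hydroxyethyl)-7-methoxy-7'-methylspiro[isoindoline-1,2'-naphtho[1,8-bc]furan]-3-one | COc1cccc2c1C1(Oc3cc(C)cc4ccc(OCc5ccccc5)c1c34)N(CCO)C2=O
F3 | step 10 | (1S,4R)-camphanate of F2, both configurations at the spiro carbon | COc1cccc2c1C1(Oc3cc(C)cc4ccc(OCc5ccccc5)c1c34)N(CCOC(=O)[C@@]13CC[C@@](C)(C(=O)O1)C3(C)C)C2=O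
F4 | step 10 | (1S,4R)-camphanate of 17, R at the spiro carbon | COc1cccc2c1[C@@]1(Oc3cc(C)cc4ccc(OCc5ccccc5)c1c34)N(CCOC(=O)[C@@]13CC[C@@](C)(C(=O)O1)C3(C)C)C2=O
F5 | step 9 | N-(2-hydroxyethyl)-3-methoxybenzamide | COc1cccc(c1)C(=O)NCCO
F6 | step 9 | N-[2-(triisopropylsilyloxy)ethyl]-3-methoxybenzamide | COc1cccc(c1)C(=O)NCCO[Si](C(C)C)(C(C)C)C(C)C
F7 | step 9 | rac-3-[2-(benzyloxy)-8-hydroxy-6-methylnaphthalen-1-yl]-3-hydroxy-4-methoxy-2-[2-(triisopropylsilyloxy)ethyl]isoindolin-1-one | COc1cccc2c1C(O)(c1c(OCc3ccccc3)ccc3cc(C)cc(O)c13)N(CCO[Si](C(C)C)(C(C)C)C(C)C)C2=O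
F8 | step 6 | 2-(benzyloxy)-8-hydroxy-6-methyl-1-naphthoic acid | Cc1cc(O)c2c(C(=O)O)c(OCc3ccccc3)ccc2c1
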